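**Plan**

- Retrosynthesis: the three O–S bonds and two benzyl ethers are cut first, leaving 5,3'-di-O-benzylquercetin. Ring C is then taken back to a flavan-3,4-diol and cut at C3–C4, and the resulting dialdehyde is cut at the O1–C2 ether bond.
- Enabling feature: in ring C the neighbouring atoms C3 and C4 both carry oxygen (the C3–O sulfate ester and the C4 carbonyl). C3–C4 is therefore a latent 1,2-diol bond that two aldehydes tethered through O1 and C2 can form by reductive coupling.
- Forward: ring A (from 2,4,6-trihydroxybenzaldehyde) and ring B with its two-carbon chain (from 3,4-dihydroxybenzaldehyde) are joined at O1–C2 by Mitsunobu etherification. Ring C then closes at C3–C4 and is oxidised to the 3-hydroxypyranone.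
- Protecting groups: benzyl on O5 and O3' stays through sulfation and MOM on O7 and O4' is removed before it, so only O3, O7 and O4' are free when SO3 is delivered.
- Stereochemistry: the target has no stereocentre. C2, C3 and C4 of the intermediates are racemic and uncontrolled, and all three become sp2 in step 12.

Key step: step 11

Assumption: the sulfate half-esters 17 and 18 are named and drawn as free acids, as the target is; 17 would be handled as its triethylammonium salt and 18 released by cold cation exchange and lyophilised at once, because aryl hydrogen sulfates hydrolyse in acid.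

**Step 1**
Reactants: 1 2,4,6-trihydroxybenzaldehyde
Product: 2 2,6-dihydroxy-4-(methoxymethoxy)benzaldehyde
Conditions: MOMCl (1.0 equiv), K2CO3 (1.1 equiv), acetone, 0 °C → rt
Reagents that add atoms: chloromethyl methyl ether, COCCl
Why: The 4-hydroxyl is the most acidic and the only one not hydrogen bonded to the formyl oxygen, so one equivalent of MOMCl should alkylate it first (regioselective Williamson-type O-alkylation).

**Step 2**
Reactants: 2 2,6-dihydroxy-4-(methoxymethoxy)benzaldehyde
Product: 3 2-(benzyloxy)-6-hydroxy-4-(methoxymethoxy)benzaldehyde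
Conditions: BnBr (1.0 equiv), K2CO3 (1.1 equiv), DMF, rt
Reagents that add atoms: benzyl bromide, BrCc1ccccc1
Why: The two ortho hydroxyls of 2 are equivalent, and after one Williamson etherification the other is held in a strong hydrogen bond to the formyl group and reacts far more slowly, so the reaction should stop at the mono-ether.

**Step 3**
Reactants: 4 3,4-dihydroxybenzaldehyde
Product: 5 3-hydroxy-4-(methoxymethoxy)benzaldehyde
Conditions: MOMCl (1.05 equiv), K2CO3 (1.1 equiv), acetone, 0 °C → rt
Reagents that add atoms: chloromethyl methyl ether, COCCl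
Why: The 4-hydroxyl, para to the formyl group, is the more acidic phenol and should be alkylated selectively under mild carbonate conditions (regioselective Williamson-type O-alkylation).

**Step 4**
Reactants: 5 3-hydroxy-4-(methoxymethoxy)benzaldehyde
Product: 6 3-(benzyloxy)-4-(methoxymethoxy)benzaldehyde
Conditions: BnBr, K2CO3, DMF, rt
Reagents that add atoms: benzyl bromide, BrCc1ccccc1
Why: Williamson ether synthesis on the only remaining phenol.

**Step 5**
Reactants: 6 3-(benzyloxy)-4-(methoxymethoxy)benzaldehyde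
Product: 7 2-(benzyloxy)-4-ethenyl-1-(methoxymethoxy)benzene
Conditions: Ph3PCH3Br, KOtBu, THF, 0 °C → rt
Reagents that add atoms: methyltriphenylphosphonium bromide, C[P+](c1ccccc1)(c1ccccc1)c1ccccc1.[Br-]
Why: Wittig methylenation of a non-enolisable aryl aldehyde; the ethers are inert to the ylide.

**Step 6**
Reactants: 7 2-(benzyloxy)-4-ethenyl-1-(methoxymethoxy)benzene
Product: 8 rac-1-[3-(benzyloxy)-4-(methoxymethoxy)phenyl]ethane-1,2-diol
Conditions: K2OsO4·2H2O (1 mol %), NMO, acetone–H2O, rt
Reagents that add atoms: 4-methylmorpholine N-oxide, C[N+]1([O-])CCOCC1; water, O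
Why: Upjohn dihydroxylation of a terminal styrene; the benzylic stereocentre is formed racemic, which is acceptable because it is erased in step 12.

**Step 7**
Reactants: 8 rac-1-[3-(benzyloxy)-4-(methoxymethoxy)phenyl]ethane-1,2-diol
Product: 9 rac-1-[3-(benzyloxy)-4-(methoxymethoxy)phenyl]-2-[(tert-butyldimethylsilyl)oxy]ethan-1-ol
Conditions: TBSCl (1.05 equiv), imidazole, CH2Cl2, 0 °C
Reagents that add atoms: tert-butyldimethylsilyl chloride, CC(C)(C)[Si](C)(C)Cl
Why: Selective silylation of the less hindered primary hydroxyl leaves the benzylic secondary hydroxyl free for etherification.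

**Step 8**
Reactants: 3 2-(benzyloxy)-6-hydroxy-4-(methoxymethoxy)benzaldehyde; 9 rac-1-[3-(benzyloxy)-4-(methoxymethoxy)phenyl]-2-[(tert-butyldimethylsilyl)oxy]ethan-1-ol
Product: 10 rac-2-(benzyloxy)-6-{1-[3-(benzyloxy)-4-(methoxymethoxy)phenyl]-2-[(tert-butyldimethylsilyl)oxy]ethoxy}-4-(methoxymethoxy)benzaldehyde
Conditions: PPh3, DIAD, THF, 0 °C → rt
Reagents that add atoms: none
Why: Mitsunobu etherification of a secondary benzylic alcohol with an acidic ortho-formyl phenol forms the O1–C2 bond; the benzylic configuration is irrelevant because the material is racemic.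

**Step 9**
Reactants: 10 rac-2-(benzyloxy)-6-{1-[3-(benzyloxy)-4-(methoxymethoxy)phenyl]-2-[(tert-butyldimethylsilyl)oxy]ethoxy}-4-(methoxymethoxy)benzaldehyde
Product: 11 rac-2-(benzyloxy)-6-{1-[3-(benzyloxy)-4-(methoxymethoxy)phenyl]-2-hydroxyethoxy}-4-(methoxymethoxy)benzaldehyde
Conditions: TBAF, AcOH, THF, 0 °C → rt
Reagents that add atoms: none
Why: Fluoride-mediated desilylation, buffered with acetic acid so that the aldehyde and the benzylic ether are not exposed to a basic alkoxide.

**Step 10**
Reactants: 11 rac-2-(benzyloxy)-6-{1-[3-(benzyloxy)-4-(methoxymethoxy)phenyl]-2-hydroxyethoxy}-4-(methoxymethoxy)benzaldehyde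
Product: 12 rac-2-(benzyloxy)-6-{1-[3-(benzyloxy)-4-(methoxymethoxy)phenyl]-2-oxoethoxy}-4-(methoxymethoxy)benzaldehyde
Conditions: Dess–Martin periodinane, NaHCO3, CH2Cl2, 0 °C → rt; used at once without chromatography
Reagents that add atoms: none
Why: Dess–Martin oxidation converts the primary alcohol into the aldehyde under buffered, non-basic conditions, which should spare the enolisable α-aryl-α-aryloxy aldehyde from aldol closure onto the neighbouring formyl group.

**Step 11**
Reactants: 12 rac-2-(benzyloxy)-6-{1-[3-(benzyloxy)-4-(methoxymethoxy)phenyl]-2-oxoethoxy}-4-(methoxymethoxy)benzaldehyde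
Product: 13 5-(benzyloxy)-2-[3-(benzyloxy)-4-(methoxymethoxy)phenyl]-7-(methoxymethoxy)chromane-3,4-diol (racemic, mixture of diastereomers at C3 and C4)
Conditions: SmI2 (2.5 equiv, 0.1 M in THF), t-BuOH (2 equiv), THF, −78 °C → rt, slow addition of 12 at high dilution; aq. NaHCO3
Reagents that add atoms: none
Why: SmI2 transfers one electron to the conjugated aryl aldehyde, the more easily reduced carbonyl, giving a samarium-bound ketyl at C4 that adds to the aliphatic formyl carbon C3, and a second electron with protonation delivers the diol; the closest known reaction type is the SmI2-mediated intramolecular pinacol coupling of 1,5- and 1,6-dialdehydes, which tolerates α-oxygen substituents in sugar-derived dialdehydes. Ring C closes in a 6-exo-trig mode, the ketyl carbon attacking the carbonyl carbon whose oxygen stays outside the ring. The new stereocentres C3 and C4 are expected to be mainly cis through chelation of both oxygens to samarium, with the 2-aryl group pseudo-equatorial, but no control is needed because C2, C3 and C4 all become sp2 in step 12. The selectivity that matters is chemoselectivity: ketyl formation at the aryl aldehyde and C–C closure must outrun reductive loss of the α-aryloxy group from the aliphatic aldehyde and intermolecular coupling, and this is secured by the conjugation of the aryl aldehyde, the short O1–C2 tether, low temperature and slow addition at high dilution.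

**Step 12**
Reactants: 13 5-(benzyloxy)-2-[3-(benzyloxy)-4-(methoxymethoxy)phenyl]-7-(methoxymethoxy)chromane-3,4-diol
Product: 15 5-(benzyloxy)-2-[3-(benzyloxy)-4-(methoxymethoxy)phenyl]-3-hydroxy-7-(methoxymethoxy)-4H-chromen-4-one, via chromane-3,4-dione 14 (not isolated)
Conditions: IBX (2.5 equiv), DMSO, rt; aq. NaHCO3 work-up
Reagents that add atoms: none
Why: IBX oxidation of a 1,2-diol gives the 1,2-dione without C–C cleavage, and the dione should enolise through its acidic, doubly activated C2–H to the aromatic 3-hydroxy-4-pyranone.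

**Step 13**
Reactants: 15 5-(benzyloxy)-2-[3-(benzyloxy)-4-(methoxymethoxy)phenyl]-3-hydroxy-7-(methoxymethoxy)-4H-chromen-4-one
Product: 16 5-(benzyloxy)-2-[3-(benzyloxy)-4-hydroxyphenyl]-3,7-dihydroxy-4H-chromen-4-one (5,3'-di-O-benzylquercetin)
Conditions: HCl (1.25 M in MeOH), THF, 40 °C
Reagents that add atoms: none
Why: Acid-catalysed acetal exchange with methanol removes both aryl MOM ethers while the benzyl ethers stay; if the chelated 5-benzyl ether were partly lost, the hydrogen-bonded 5-hydroxyl would still be the least reactive site in step 14.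

**Step 14**
Reactants: 16 5-(benzyloxy)-2-[3-(benzyloxy)-4-hydroxyphenyl]-3,7-dihydroxy-4H-chromen-4-one
Product: 17 5-(benzyloxy)-2-[3-(benzyloxy)-4-(sulfooxy)phenyl]-4-oxo-4H-chromene-3,7-diyl bis(hydrogen sulfate), handled as its tris(triethylammonium) salt
Conditions: SO3·NMe3 (excess), Et3N, DMF, 60 °C
Reagents that add atoms: sulfur trioxide–trimethylamine complex, C[N+](C)(C)S(=O)(=O)[O-]
Why: O-Sulfation of phenols and of the flavonol 3-hydroxyl with a sulfur trioxide–amine complex can be driven to completion because the only free hydroxyls are the three to be sulfated.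

**Step 15**
Reactants: 17 5-(benzyloxy)-2-[3-(benzyloxy)-4-(sulfooxy)phenyl]-4-oxo-4H-chromene-3,7-diyl bis(hydrogen sulfate)
Product: 18 quercetin 3,4',7-trisulfate, 5-hydroxy-2-[3-hydroxy-4-(sulfooxy)phenyl]-4-oxo-4H-chromene-3,7-diyl bis(hydrogen sulfate)
Conditions: H2 (1 atm), 10% Pd/C, MeOH–H2O, rt; then Dowex 50W (H+ form), H2O, 0 °C, lyophilise
Reagents that add atoms: none
Why: Catalytic hydrogenolysis cleaves the two benzyl aryl ethers and leaves aryl sulfate esters and the tetrasubstituted pyranone double bond untouched.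

**Compound list**

1 | 2,4,6-trihydroxybenzaldehyde | O=Cc1c(O)cc(O)cc1O | starting material
2 | 2,6-dihydroxy-4-(methoxymethoxy)benzaldehyde | O=Cc1c(O)cc(OCOC)cc1O | intermediate
3 | 2-(benzyloxy)-6-hydroxy-4-(methoxymethoxy)benzaldehyde | O=Cc1c(O)cc(OCOC)cc1OCc1ccccc1 | intermediate
4 | 3,4-dihydroxybenzaldehyde | O=Cc1ccc(O)c(O)c1 | starting material
5 | 3-hydroxy-4-(methoxymethoxy)benzaldehyde | O=Cc1ccc(OCOC)c(O)c1 | intermediate
6 | 3-(benzyloxy)-4-(methoxymethoxy)benzaldehyde | O=Cc1ccc(OCOC)c(OCc2ccccc2)c1 | intermediate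
7 | 2-(benzyloxy)-4-ethenyl-1-(methoxymethoxy)benzene | C=Cc1ccc(OCOC)c(OCc2ccccc2)c1 | intermediate
8 | rac-1-[3-(benzyloxy)-4-(methoxymethoxy)phenyl]ethane-1,2-diol | OCC(O)c1ccc(OCOC)c(OCc2ccccc2)c1 | intermediate
9 | rac-1-[3-(benzyloxy)-4-(methoxymethoxy)phenyl]-2-[(tert-butyldimethylsilyl)oxy]ethan-1-ol | CC(C)(C)[Si](C)(C)OCC(O)c1ccc(OCOC)c(OCc2ccccc2)c1 | intermediate
10 | rac-2-(benzyloxy)-6-{1-[3-(benzyloxy)-4-(methoxymethoxy)phenyl]-2-[(tert-butyldimethylsilyl)oxy]ethoxy}-4-(methoxymethoxy)benzaldehyde | O=Cc1c(OCc2ccccc2)cc(OCOC)cc1OC(CO[Si](C)(C)C(C)(C)C)c1ccc(OCOC)c(OCc2ccccc2)c1 | intermediate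
11 | rac-2-(benzyloxy)-6-{1-[3-(benzyloxy)-4-(methoxymethoxy)phenyl]-2-hydroxyethoxy}-4-(methoxymethoxy)benzaldehyde | O=Cc1c(OCc2ccccc2)cc(OCOC)cc1OC(CO)c1ccc(OCOC)c(OCc2ccccc2)c1 | intermediate
12 | rac-2-(benzyloxy)-6-{1-[3-(benzyloxy)-4-(methoxymethoxy)phenyl]-2-oxoethoxy}-4-(methoxymethoxy)benzaldehyde | O=CC(Oc1cc(OCOC)cc(OCc2ccccc2)c1C=O)c1ccc(OCOC)c(OCc2ccccc2)c1 | intermediate
13 | 5-(benzyloxy)-2-[3-(benzyloxy)-4-(methoxymethoxy)phenyl]-7-(methoxymethoxy)chromane-3,4-diol (racemic, diastereomer mixture) | OC1C(O)c2c(OCc3ccccc3)cc(OCOC)cc2OC1c1ccc(OCOC)c(OCc2ccccc2)c1 | intermediate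
14 | rac-5-(benzyloxy)-2-[3-(benzyloxy)-4-(methoxymethoxy)phenyl]-7-(methoxymethoxy)chromane-3,4-dione (not isolated) | O=C1C(=O)c2c(OCc3ccccc3)cc(OCOC)cc2OC1c1ccc(OCOC)c(OCc2ccccc2)c1 | intermediate
15 | 5-(benzyloxy)-2-[3-(benzyloxy)-4-(methoxymethoxy)phenyl]-3-hydroxy-7-(methoxymethoxy)-4H-chromen-4-one | O=c1c(O)c(-c2ccc(OCOC)c(OCc3ccccc3)c2)oc2cc(OCOC)cc(OCc3ccccc3)c12 | intermediate
16 | 5-(benzyloxy)-2-[3-(benzyloxy)-4-hydroxyphenyl]-3,7-dihydroxy-4H-chromen-4-one | O=c1c(O)c(-c2ccc(O)c(OCc3ccccc3)c2)oc2cc(O)cc(OCc3ccccc3)c12 | intermediate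
17 | 5-(benzyloxy)-2-[3-(benzyloxy)-4-(sulfooxy)phenyl]-4-oxo-4H-chromene-3,7-diyl bis(hydrogen sulfate) | O=c1c(OS(=O)(=O)O)c(-c2ccc(OS(=O)(=O)O)c(OCc3ccccc3)c2)oc2cc(OS(=O)(=O)O)cc(OCc3ccccc3)c12 | intermediate
18 | quercetin 3,4',7-trisulfate | O=c1c(OS(=O)(=O)O)c(-c2ccc(OS(=O)(=O)O)c(O)c2)oc2cc(OS(=O)(=O)O)cc(O)c12 | target

**Step count**

Total: 15 steps. Longest linear sequence: 13 steps (steps 3–15 from 3,4-dihydroxybenzaldehyde); the ring A branch (steps 1–2) joins at step 8.

**Steps most likely to fail**

Step 11. The first electron may instead enter the aliphatic aldehyde and lead to expulsion of the aryloxide (reductive cleavage of O1–C2), or the ketyl may couple intermolecularly or be reduced to the carbinol before it closes. The fallback gives up reductive closure and builds the flavonol by the Algar–Flynn–Oyamada reaction; it sets out from aldehyde 6 and returns at flavonol 15. Commercial 1-(2,4,6-trihydroxyphenyl)ethan-1-one would be protected as in steps 1 and 2 (MOMCl, K2CO3; then BnBr, K2CO3) to give 1-[2,6-dihydroxy-4-(methoxymethoxy)phenyl]ethan-1-one F1 and then 1-[2-(benzyloxy)-6-hydroxy-4-(methoxymethoxy)phenyl]ethan-1-one F2. Claisen–Schmidt condensation of this ketone with 6 (KOH, EtOH, rt) should give (E)-1-[2-(benzyloxy)-6-hydroxy-4-(methoxymethoxy)phenyl]-3-[3-(benzyloxy)-4-(methoxymethoxy)phenyl]prop-2-en-1-one F3. Alkaline hydrogen peroxide (H2O2, NaOH, MeOH, 0 °C) should then cyclise and oxidise the chalcone to 15. Aurone formation, favoured by the 6'-benzyloxy group, is the side path to watch for.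

Step 8. The activated, electron-rich benzylic oxyphosphonium may ionise before the hindered, hydrogen-bonded phenol attacks, leading to elimination or to alkylation on the ring carbon. The fallback separates activation from bond formation; it sets out from alcohol 9 and returns at ether 10. Treatment of 9 with SOCl2 and pyridine (CH2Cl2, −20 °C) should give rac-{2-[3-(benzyloxy)-4-(methoxymethoxy)phenyl]-2-chloroethoxy}(tert-butyl)dimethylsilane F4. This labile chloride would be used crude to alkylate the caesium phenoxide of 3 (Cs2CO3, DMF, 0 °C → rt) in a Williamson etherification.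

Step 12. The doubly activated benzylic C4 carbinol may ionise under the mildly acidic iodine reagent, or oxidation may stall after one carbinol or go on to attack the electron-rich flavonol. The fallback oxidises the two carbinols in separate, chemoselective stages; it sets out from diol 13 and returns at flavonol 15. Activated MnO2 (CH2Cl2, rt) should oxidise only the benzylic C4 carbinol to give 5-(benzyloxy)-2-[3-(benzyloxy)-4-(methoxymethoxy)phenyl]-3-hydroxy-7-(methoxymethoxy)-2,3-dihydro-4H-chromen-4-one F5. Dess–Martin periodinane (NaHCO3, CH2Cl2) should then oxidise this α-ketol, which cannot undergo glycol cleavage, to dione 14, which tautomerises to 15.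

**Further compounds**

F1 | step 11 | 1-[2,6-dihydroxy-4-(methoxymethoxy)phenyl]ethan-1-one | CC(=O)c1c(O)cc(OCOC)cc1O
F2 | step 11 | 1-[2-(benzyloxy)-6-hydroxy-4-(methoxymethoxy)phenyl]ethan-1-one | CC(=O)c1c(O)cc(OCOC)cc1OCc1ccccc1
F3 | step 11 | (E)-1-[2-(benzyloxy)-6-hydroxy-4-(methoxymethoxy)phenyl]-3-[3-(benzyloxy)-4-(methoxymethoxy)phenyl]prop-2-en-1-one | O=C(/C=C/c1ccc(OCOC)c(OCc2ccccc2)c1)c1c(O)cc(OCOC)cc1OCc1ccccc1
F4 | step 8 | rac-{2-[3-(benzyloxy)-4-(methoxymethoxy)phenyl]-2-chloroethoxy}(tert-butyl)dimethylsilane | CC(C)(C)[Si](C)(C)OCC(Cl)c1ccc(OCOC)c(OCc2ccccc2)c1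
F5 | step 12 | 5-(benzyloxy)-2-[3-(benzyloxy)-4-(methoxymethoxy)phenyl]-3-hydroxy-7-(methoxymethoxy)-2,3-dihydro-4H-chromen-4-one (racemic, diastereomer mixture) | O=C1c2c(OCc3ccccc3)cc(OCOC)cc2OC(c2ccc(OCOC)c(OCc3ccccc3)c2)C1O
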